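I start from the constants 2.87 × 10⁻⁴ /s and 0.00260 /M/s, which belong to the two ways forward out of the open intermediate.

    substrate + coupling partner ⇌ open intermediate (K1 = 99 /M, k1 = 0.00785 /M/s)
    open intermediate → target (k2 = 2.87 × 10⁻⁴ /s)
    2 coupling partner → self-condensation product (k3 = 0.0117 /M/s)
    open intermediate + capture agent → trapped intermediate (k4 = 0.00260 /M/s)

the same everywhere: substrate 24 mM; coupling partner 24.0 mM; time 1.5 h
- epsilon: capture agent 2.50 mM
- zeta: capture agent 4.00 mM
- eta: capture agent 5.00 mM
- gamma: capture agent 8.00 mM

- for a step with 2 of a species take k times the square, and two of it per event
- "hardly changes" means that all values lie within two and a half points (for a concentration: within two and a half percent of the largest)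
- run time (epsilon): 1.5 h

- amount of target at the end, in percent of the substrate charged for epsilon, zeta, eta, gamma, in this order
- how that number moves from the first to the last of them (falls all the way / rises all the way / falls, then rises / rises, then falls / hardly changes)

The target step gives the open intermediate a half-life of 0.671 h, so the run of 1.5 h holds 2.24 such half-lives. Capture is pseudo-first-order in the open intermediate. In epsilon, its constant, the capture constant times [capture agent], divided by the target constant, gives 2.26 %. I carry this ratio as the leak: trapped intermediate made per target made. Both steps draw on the same [open intermediate], so the leak needs no knowledge of how much stands there, as long as [capture agent] stays near its charge.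

Now I read the settings row by row. The leak is 2.26 % in epsilon, 3.62 % in zeta, 4.53 % in eta and 7.25 % in gamma. Even in gamma, capture alone has a half-life of 9.26 h, longer than the run.

I count one target lost per trapped intermediate, so my estimate of the fall from epsilon to gamma is 4.99 % of the level of target. For that level I have a rough start value. With these charges, self-condensation consumes coupling partner 2.98 times as fast as the forward step does at the start, so the forward step then gets 25.1 % of it. The two charges are equal, so I take that start share as a rough level of target in percent of the substrate charged. That puts the fall across the row near 1.3 percentage points, inside the margin, so I commit to a row that hardly changes. My reckoning stops there, because it gives the spread and no firm level.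

The forecast gives 17.8 %, 17.7 %, 17.6 % and 17.4 %, a row that hardly changes, on the ground “Treat the trap as a small perturbation”.

The four flasks give 17.3 %, 17.2 %, 17.1 % and 16.9 %, so the row hardly changes. At 1.50 h in epsilon, open intermediate goes to target 46 times as fast as to trapped intermediate, and the leak applied to the target of epsilon gives 0.391 % of the substrate charged, against 0.384 % trapped intermediate in the flask. In gamma, the same product gives 1.23 %, and the flask holds 1.20 % trapped intermediate at 1.50 h.

The constants are made up.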